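**Assumptions.** The SMILES fixes only the three stereogenic carbons (1R,3R in the tetrahydroisoquinoline half, 3R in the dihydroisoquinoline half). The two isoquinoline–naphthalene axes are configurationally stable but undefined in the string, and the central binaphthyl axis rotates freely. The route therefore sets the three carbon centres and separates the atropo-diastereomers at the monomer stage; the SMILES below carry no axis descriptor. Compounds 1, 3, 5, 8 and 17 are taken as commercial.

## Retrosynthetic overview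

1. Target ⇐ global O-debenzylation of 27 ⇐ Suzuki union (central, freely rotating bond) of tetrahydroisoquinoline bromide 16 and dihydroisoquinoline boronate 26.
2. Key step: neither hindered isoquinoline–naphthalene bond is made by cross-coupling. Each comes from 1,2-addition of an aryllithium to the C4 carbonyl of one bromonaphthoquinone 7, then aromatisation of the p-quinol. C4=O becomes the axis, C1=O the naphthol OH, and C2–Br the handle for the central bond.
3. Both N-heterocycles are closed after the axes by Bischler–Napieralski (only one ortho position is left); trans-selective hydride reduction is applied to the tetrahydro half only.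
4. Both aryl units come from one D-alaninol-derived zinc reagent (sets both C3 centres) by Negishi coupling; quinone 7 comes from a Diels–Alder reaction of 2,6-dibromobenzoquinone.
5. Ring order: naphthoquinone ring → aryl–naphthalene bond and aromatisation → dihydroisoquinoline rings → tetrahydroisoquinoline → union.

## Route

### Shared building blocks

**Step 1**
Reactants: 1, tert-butyl (R)-(1-hydroxypropan-2-yl)carbamate (N-Boc-D-alaninol)
Product: 2, tert-butyl (R)-(1-iodopropan-2-yl)carbamate
Conditions: I2, PPh3, imidazole, CH2Cl2, 0 °C → rt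
Reagents that add atoms: iodine, II
Why: Appel-type iodination of the primary alcohol; the stereocentre is not involved and stays R.

**Step 2**
Reactants: 3, methyl 3-methylbut-2-enoate
Product: 4, [(1-methoxy-3-methylbuta-1,3-dien-1-yl)oxy]trimethylsilane
Conditions: LDA, THF, −78 °C; TMSCl, −78 °C → rt; distil
Reagents that add atoms: chlorotrimethylsilane, C[Si](C)(C)Cl
Why: γ-deprotonation and O-silylation of the dienolate gives the vinylketene silyl acetal (silyl dienol ether formation).

**Step 3**
Reactants: 4; 5, 2,6-dibromo-1,4-benzoquinone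
Product: 6, 2-bromo-8-hydroxy-6-methylnaphthalene-1,4-dione
Conditions: CH2Cl2, −30 °C → rt; then silica gel / dilute HCl work-up
Reagents that add atoms: none
Why: Regioselective Diels–Alder reaction in which the nucleophilic CH2 terminus of the diene bonds to the unbrominated quinone carbon; loss of HBr and MeOH/TMS aromatises the new ring, placing OH peri to the carbonyl that keeps its neighbouring Br.

**Step 4**
Reactants: 6
Product: 7, 2-bromo-8-methoxy-6-methylnaphthalene-1,4-dione
Conditions: MeI, Ag2O, CH2Cl2, rt, dark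
Reagents that add atoms: iodomethane, CI
Why: Ag2O-mediated Williamson methylation of the hydrogen-bonded peri-hydroxyl, standard for juglones.

### Tetrahydroisoquinoline half

**Step 5**
Reactants: 2; 8, 1,3-bis(benzyloxy)-5-bromobenzene
Product: 9, tert-butyl (R)-{1-[3,5-bis(benzyloxy)phenyl]propan-2-yl}carbamate
Conditions: 2, Zn dust (I2-activated), DMF, rt; then 8, Pd2(dba)3 (2.5 mol %), SPhos (5 mol %), 50 °C
Reagents that add atoms: none
Why: Negishi sp3–sp2 coupling of the β-amido alkylzinc iodide (Jackson-type reagent); the R centre is β to zinc and untouched.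

**Step 6**
Reactants: 9
Product: 10, (R)-N-{1-[3,5-bis(benzyloxy)phenyl]propan-2-yl}acetamide
Conditions: TFA, CH2Cl2, 0 °C; concentrate; Ac2O, Et3N, CH2Cl2, rt
Reagents that add atoms: acetic anhydride, CC(=O)OC(C)=O
Why: Boc acidolysis then N-acetylation installs the C1–CH3 carbon needed for the later Bischler–Napieralski closure.

**Step 7**
Reactants: 10
Product: 11, (R)-N-{1-[3,5-bis(benzyloxy)-2-bromophenyl]propan-2-yl}acetamide
Conditions: NBS, MeCN, 0 °C, dark
Reagents that add atoms: N-bromosuccinimide, O=C1CCC(=O)N1Br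
Why: Electrophilic aromatic bromination of a 3,5-dialkoxy-alkylbenzene goes ortho to the alkyl chain and para to an alkoxy group rather than between the two alkoxy groups; the ring is symmetric, so one product forms.

**Step 8**
Reactants: 11; 7
Product: 12, N-[(2R)-1-{3,5-bis(benzyloxy)-2-(3-bromo-1-hydroxy-5-methoxy-7-methyl-4-oxo-1,4-dihydronaphthalen-1-yl)phenyl}propan-2-yl]acetamide (p-quinol, epimer mixture at the carbinol carbon, used crude)
Conditions: 11, MeLi (1.05 equiv), THF, −78 °C; t-BuLi (2.0 equiv), −78 °C; cannulate into 7 (1.3 equiv), THF, −78 °C; NH4Cl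
Reagents that add atoms: none
Why: Br–Li exchange on the N-lithio amide gives a di-ortho-substituted aryllithium that adds 1,2 to C4=O of the quinone (organolithium addition to a quinone giving a p-quinol); C1=O is flanked by Br, peri to OMe and deactivated by it, and the unselective carbinol centre is destroyed in step 9.

**Step 9**
Reactants: 12
Product: 13, (R)-N-{1-[3,5-bis(benzyloxy)-2-(3-bromo-4-hydroxy-5-methoxy-7-methylnaphthalen-1-yl)phenyl]propan-2-yl}acetamide (about 1:1 atropo-diastereomers)
Conditions: NaBH4, CeCl3·7H2O, MeOH–THF, −40 °C; then 2 M HCl, THF, rt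
Reagents that add atoms: none
Why: Luche 1,2-reduction of the bromo-enone, then acid ionisation of the tertiary doubly benzylic carbinol and loss of the C1 proton aromatises the ring (reductive aromatisation of a p-quinol); the vinyl bromide and benzyl ethers are untouched.

**Step 10**
Reactants: 13
Product: 14, (R)-N-{1-[3,5-bis(benzyloxy)-2-(4-(benzyloxy)-3-bromo-5-methoxy-7-methylnaphthalen-1-yl)phenyl]propan-2-yl}acetamide
Conditions: BnBr, Cs2CO3, DMF, rt
Reagents that add atoms: benzyl bromide, BrCc1ccccc1
Why: Williamson etherification of the naphthol; the amide N–H is not deprotonated by carbonate.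

**Step 11**
Reactants: 14
Product: 15, (R)-6,8-bis(benzyloxy)-5-[4-(benzyloxy)-3-bromo-5-methoxy-7-methylnaphthalen-1-yl]-1,3-dimethyl-3,4-dihydroisoquinoline
Conditions: Tf2O, 2-chloropyridine, CH2Cl2, −78 °C → rt
Reagents that add atoms: none
Why: Bischler–Napieralski cyclodehydration through the nitrilium ion onto the only free ortho position, which is para to one OBn and ortho to the other; C3 is not epimerisable.

**Step 12**
Reactants: 15
Product: 16, (1R,3R)-6,8-bis(benzyloxy)-5-[4-(benzyloxy)-3-bromo-5-methoxy-7-methylnaphthalen-1-yl]-1,3-dimethyl-1,2,3,4-tetrahydroisoquinoline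
Conditions: LiAlH4, AlMe3, THF, −78 → 0 °C; separate atropo-diastereomers (prep. HPLC), carry one
Reagents that add atoms: none
Why: Substrate-controlled hydride delivery to the AlMe3-complexed imine gives the 1,3-trans isomer, so 3R sets 1R (the established trans-selective reduction of 1,3-dimethyl-3,4-dihydroisoquinolines; NaBH4 would give cis); the aryl bromide is inert at this temperature.

### Dihydroisoquinoline half

**Step 13**
Reactants: 2; 17, 3-bromo-5-methoxyphenol
Product: 18, tert-butyl (R)-[1-(3-hydroxy-5-methoxyphenyl)propan-2-yl]carbamate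
Conditions: 2 (2 equiv), Zn dust, DMF, rt; then 17, Pd2(dba)3, SPhos, 50 °C
Reagents that add atoms: none
Why: The same Negishi coupling; the weakly basic alkylzinc iodide tolerates the free phenol under SPhos conditions.

**Step 14**
Reactants: 18
Product: 19, (R)-3-(2-acetamidopropyl)-5-methoxyphenyl acetate
Conditions: TFA, CH2Cl2; concentrate; Ac2O, pyridine, DMAP (cat.), rt
Reagents that add atoms: acetic anhydride, CC(=O)OC(C)=O (two acetyl groups)
Why: Boc removal then N,O-diacetylation; the aryl acetate turns that oxygen into a weak donor for the next step.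

**Step 15**
Reactants: 19
Product: 20, (R)-3-(2-acetamidopropyl)-2-bromo-5-methoxyphenyl acetate
Conditions: NBS, MeCN, 0 °C → rt, dark
Reagents that add atoms: N-bromosuccinimide, O=C1CCC(=O)N1Br
Why: Electrophilic bromination is governed by OMe, the only strong donor, and goes para to it, which is the position between the chain and the acetoxy group.

**Step 16**
Reactants: 20
Product: 21, (R)-N-{1-[3-(benzyloxy)-2-bromo-5-methoxyphenyl]propan-2-yl}acetamide
Conditions: K2CO3, MeOH, rt; then switch to DMF, BnBr, 50 °C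
Reagents that add atoms: benzyl bromide, BrCc1ccccc1
Why: Methanolysis of the aryl acetate and Williamson benzylation of the phenoxide give an organolithium-compatible ether ortho to Br.

**Step 17**
Reactants: 21; 7
Product: 22, N-[(2R)-1-{3-(benzyloxy)-2-(3-bromo-1-hydroxy-5-methoxy-7-methyl-4-oxo-1,4-dihydronaphthalen-1-yl)-5-methoxyphenyl}propan-2-yl]acetamide (p-quinol, epimer mixture, used crude)
Conditions: as step 8 (MeLi; t-BuLi; then 7, THF, −78 °C)
Reagents that add atoms: none
Why: The same amide-dianion aryllithium 1,2-addition to C4=O of the quinone as in step 8.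

**Step 18**
Reactants: 22
Product: 23, (R)-N-{1-[3-(benzyloxy)-2-(3-bromo-4-hydroxy-5-methoxy-7-methylnaphthalen-1-yl)-5-methoxyphenyl]propan-2-yl}acetamide (about 1:1 atropo-diastereomers)
Conditions: NaBH4, CeCl3·7H2O, MeOH–THF, −40 °C; then 2 M HCl, THF, rt
Reagents that add atoms: none
Why: Luche reduction and dehydrative aromatisation of the p-quinol, as in step 9.

**Step 19**
Reactants: 23
Product: 24, (R)-N-{1-[3-(benzyloxy)-2-(4-(benzyloxy)-3-bromo-5-methoxy-7-methylnaphthalen-1-yl)-5-methoxyphenyl]propan-2-yl}acetamide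
Conditions: BnBr, Cs2CO3, DMF, rt
Reagents that add atoms: benzyl bromide, BrCc1ccccc1
Why: Williamson etherification of the naphthol.

**Step 20**
Reactants: 24
Product: 25, (R)-6-(benzyloxy)-5-[4-(benzyloxy)-3-bromo-5-methoxy-7-methylnaphthalen-1-yl]-8-methoxy-1,3-dimethyl-3,4-dihydroisoquinoline
Conditions: Tf2O, 2-chloropyridine, CH2Cl2, −78 °C → rt; separate atropo-diastereomers, carry one
Reagents that add atoms: none
Why: Bischler–Napieralski closure at the only free ortho position (para to OBn, ortho to OMe) fixes the 6-OBn/8-OMe pattern; 3R is untouched.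

**Step 21**
Reactants: 25
Product: 26, (R)-6-(benzyloxy)-5-[4-(benzyloxy)-5-methoxy-7-methyl-3-(4,4,5,5-tetramethyl-1,3,2-dioxaborolan-2-yl)naphthalen-1-yl]-8-methoxy-1,3-dimethyl-3,4-dihydroisoquinoline
Conditions: B2pin2, Pd(dppf)Cl2, KOAc, dioxane, 90 °C
Reagents that add atoms: bis(pinacolato)diboron, CC1(C)OB(OC1(C)C)B1OC(C)(C)C(C)(C)O1
Why: Miyaura borylation of the aryl bromide; the ketimine is inert to Pd/KOAc.

### Union and deprotection

**Step 22**
Reactants: 16; 26
Product: 27, penta-O-benzyl michellamine F (tetrahydro half: 6,8-di-OBn, N–H; dihydro half: 6-OBn, 8-OMe; both naphthol oxygens benzylated)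
Conditions: Pd(OAc)2, SPhos, K3PO4, toluene–H2O, 80 °C
Reagents that add atoms: none
Why: Suzuki–Miyaura cross-coupling forms the central biaryl bond, which has only two ortho substituents and is not stereogenic; hetero-selectivity is guaranteed by the Br/Bpin pairing, and the hindered N–H and the imine are tolerated.

**Step 23**
Reactants: 27
Product: 28, michellamine F
Conditions: BCl3, pentamethylbenzene, CH2Cl2, −78 °C; MeOH quench; NaHCO3; Ar atmosphere
Reagents that add atoms: none
Why: Lewis-acid debenzylation with a cation scavenger cleaves the five aryl benzyl ethers at −78 °C without touching the three methyl ethers, the C=N bond (which hydrogenolysis would reduce) or the stereocentres.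

## Compound list

1 | tert-butyl (R)-(1-hydroxypropan-2-yl)carbamate | C[C@H](CO)NC(=O)OC(C)(C)C | starting material
2 | tert-butyl (R)-(1-iodopropan-2-yl)carbamate | C[C@H](CI)NC(=O)OC(C)(C)C | intermediate
3 | methyl 3-methylbut-2-enoate | COC(=O)C=C(C)C | starting material
4 | [(1-methoxy-3-methylbuta-1,3-dien-1-yl)oxy]trimethylsilane | C=C(C)C=C(OC)O[Si](C)(C)C | intermediate
5 | 2,6-dibromo-1,4-benzoquinone | O=C1C=C(Br)C(=O)C(Br)=C1 | starting material
6 | 2-bromo-8-hydroxy-6-methylnaphthalene-1,4-dione | Cc1cc(O)c2C(=O)C(Br)=CC(=O)c2c1 | intermediate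
7 | 2-bromo-8-methoxy-6-methylnaphthalene-1,4-dione | COc1cc(C)cc2C(=O)C=C(Br)C(=O)c12 | intermediate
8 | 1,3-bis(benzyloxy)-5-bromobenzene | Brc1cc(OCc2ccccc2)cc(OCc2ccccc2)c1 | starting material
9 | tert-butyl (R)-{1-[3,5-bis(benzyloxy)phenyl]propan-2-yl}carbamate | C[C@H](Cc1cc(OCc2ccccc2)cc(OCc2ccccc2)c1)NC(=O)OC(C)(C)C | intermediate
10 | (R)-N-{1-[3,5-bis(benzyloxy)phenyl]propan-2-yl}acetamide | C[C@H](Cc1cc(OCc2ccccc2)cc(OCc2ccccc2)c1)NC(C)=O | intermediate
11 | (R)-N-{1-[3,5-bis(benzyloxy)-2-bromophenyl]propan-2-yl}acetamide | C[C@H](Cc1cc(OCc2ccccc2)cc(OCc2ccccc2)c1Br)NC(C)=O | intermediate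
12 | p-quinol of the tetrahydro series (carbinol carbon unselective) | C[C@H](Cc1cc(OCc2ccccc2)cc(OCc2ccccc2)c1C1(O)C=C(Br)C(=O)c2c(OC)cc(C)cc21)NC(C)=O | intermediate
13 | (R)-N-{1-[3,5-bis(benzyloxy)-2-(3-bromo-4-hydroxy-5-methoxy-7-methylnaphthalen-1-yl)phenyl]propan-2-yl}acetamide | C[C@H](Cc1cc(OCc2ccccc2)cc(OCc2ccccc2)c1-c1cc(Br)c(O)c2c(OC)cc(C)cc12)NC(C)=O | intermediate
14 | O-benzyl ether of 13 | C[C@H](Cc1cc(OCc2ccccc2)cc(OCc2ccccc2)c1-c1cc(Br)c(OCc2ccccc2)c2c(OC)cc(C)cc12)NC(C)=O | intermediate
15 | (R)-6,8-bis(benzyloxy)-5-[4-(benzyloxy)-3-bromo-5-methoxy-7-methylnaphthalen-1-yl]-1,3-dimethyl-3,4-dihydroisoquinoline | C[C@@H]1Cc2c(-c3cc(Br)c(OCc4ccccc4)c4c(OC)cc(C)cc34)c(OCc3ccccc3)cc(OCc3ccccc3)c2C(C)=N1 | intermediate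
16 | (1R,3R)-6,8-bis(benzyloxy)-5-[4-(benzyloxy)-3-bromo-5-methoxy-7-methylnaphthalen-1-yl]-1,3-dimethyl-1,2,3,4-tetrahydroisoquinoline | C[C@@H]1Cc2c(-c3cc(Br)c(OCc4ccccc4)c4c(OC)cc(C)cc34)c(OCc3ccccc3)cc(OCc3ccccc3)c2[C@@H](C)N1 | intermediate
17 | 3-bromo-5-methoxyphenol | COc1cc(O)cc(Br)c1 | starting material
18 | tert-butyl (R)-[1-(3-hydroxy-5-methoxyphenyl)propan-2-yl]carbamate | C[C@H](Cc1cc(O)cc(OC)c1)NC(=O)OC(C)(C)C | intermediate
19 | (R)-3-(2-acetamidopropyl)-5-methoxyphenyl acetate | C[C@H](Cc1cc(OC)cc(OC(C)=O)c1)NC(C)=O | intermediate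
20 | (R)-3-(2-acetamidopropyl)-2-bromo-5-methoxyphenyl acetate | C[C@H](Cc1cc(OC)cc(OC(C)=O)c1Br)NC(C)=O | intermediate
21 | (R)-N-{1-[3-(benzyloxy)-2-bromo-5-methoxyphenyl]propan-2-yl}acetamide | C[C@H](Cc1cc(OC)cc(OCc2ccccc2)c1Br)NC(C)=O | intermediate
22 | p-quinol of the dihydro series (carbinol carbon unselective) | C[C@H](Cc1cc(OC)cc(OCc2ccccc2)c1C1(O)C=C(Br)C(=O)c2c(OC)cc(C)cc21)NC(C)=O | intermediate
23 | (R)-N-{1-[3-(benzyloxy)-2-(3-bromo-4-hydroxy-5-methoxy-7-methylnaphthalen-1-yl)-5-methoxyphenyl]propan-2-yl}acetamide | C[C@H](Cc1cc(OC)cc(OCc2ccccc2)c1-c1cc(Br)c(O)c2c(OC)cc(C)cc12)NC(C)=O | intermediate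
24 | O-benzyl ether of 23 | C[C@H](Cc1cc(OC)cc(OCc2ccccc2)c1-c1cc(Br)c(OCc2ccccc2)c2c(OC)cc(C)cc12)NC(C)=O | intermediate
25 | (R)-6-(benzyloxy)-5-[4-(benzyloxy)-3-bromo-5-methoxy-7-methylnaphthalen-1-yl]-8-methoxy-1,3-dimethyl-3,4-dihydroisoquinoline | C[C@@H]1Cc2c(-c3cc(Br)c(OCc4ccccc4)c4c(OC)cc(C)cc34)c(OCc3ccccc3)cc(OC)c2C(C)=N1 | intermediate
26 | pinacol boronate of 25 (Bpin in place of Br) | C[C@@H]1Cc2c(-c3cc(B4OC(C)(C)C(C)(C)O4)c(OCc4ccccc4)c4c(OC)cc(C)cc34)c(OCc3ccccc3)cc(OC)c2C(C)=N1 | intermediate
27 | penta-O-benzyl michellamine F | C[C@@H]1Cc2c(-c3cc(-c4cc(-c5c(OCc6ccccc6)cc(OC)c6c5C[C@@H](C)N=C6C)c5cc(C)cc(OC)c5c4OCc4ccccc4)c(OCc4ccccc4)c4c(OC)cc(C)cc34)c(OCc3ccccc3)cc(OCc3ccccc3)c2[C@@H](C)N1 | intermediate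
28 | michellamine F | COc1cc(O)c(-c2cc(-c3cc(-c4c(O)cc(O)c5c4C[C@@H](C)N[C@@H]5C)c4cc(C)cc(OC)c4c3O)c(O)c3c(OC)cc(C)cc23)c2c1C(C)=N[C@H](C)C2 | target

## Summary

Total steps: 23.
Longest linear sequence: 12 (steps 1, 13–23).

Steps most likely to fail:

1. **Steps 8 and 17 (aryllithium addition to bromoquinone 7).** Electron transfer, Br–Li exchange on the quinone or attack at C1=O could compete. Fallback: reverse the polarity and make the bond by Pd catalysis. Borylate 11/21 and Suzuki-couple with 4-bromo-1-(benzyloxy)-8-methoxy-6-methylnaphthalene; then install the C2 bromide by debenzylation and ortho-bromination (the para position is blocked).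
2. **Step 15 (bromination para to OMe at a site flanked by two substituents).** Fallback: change the directing logic. Start from 3-(benzyloxy)-5-bromophenol (mono-benzylated 5-bromoresorcinol), attach the chain by the same Negishi coupling, brominate para to the free OH (Bu4NBr3), then O-methylate.
3. **Step 23 (five-fold BCl3 debenzylation on a dimer carrying an imine and a secondary amine).** Fallback: reorder the endgame. Debenzylate monomers 16 and 25 separately with BCl3, borylate the dihydro monomer, and run the Suzuki union on the unprotected phenols as the last step.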